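The cycloheptenone ring (C1 ketone, C2, C3, C4, quaternary C5, C6, C7) is disconnected at C3–C4. An intramolecular nickel-catalysed reductive coupling joins a neopentyl iodide (C4) to a (Z)-β-iodoenone (C3), closing the ring and creating the cis-enone in one operation; because C4 lies between sp2 C3 and quaternary C5, a nickel alkyl at C4 has no β-hydrogen. The precursor is an open-chain diiodide that already carries C5, C6 and C7, with both carbonyl arms as dioxolanes and the side-chain alkene held in the terminal position, outside 5-exo reach of the C4 radical. C4–I is made before any C1 acyl group exists, which rules out lactone formation during iodination.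

Key step: step 14

Remark: the ring centres are fixed as 5S,6S,7S before ring closure; the ligand antipode in step 1 is the one that gives (R)-3; the hydroperoxide centre formed in step 20 is not controlled and the (S)-epimer is isolated by HPLC.

Step 1
Reactants: 1 5,6-dihydro-2H-pyran-2-one; 2 (1,3-dioxolan-2-ylmethyl)magnesium bromide
Product: 3 (R)-4-(1,3-dioxolan-2-ylmethyl)oxan-2-one
Conditions: CuBr·SMe2 (5 mol %), (R)-Tol-BINAP (6 mol %), t-BuOMe/THF, −40 °C; aq. NH4Cl
Reagents that add atoms: none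
Why: Copper-catalysed asymmetric conjugate addition of a Grignard reagent to the unsaturated δ-lactone should install the acetal-protected two-carbon arm directly at C6 (an open-chain 2,2-dialkoxyethyl metal would eliminate, the cyclic acetal reagent does not), the chiral diphosphine–copper complex choosing the enone face and thereby setting the (R) centre from which C5 and C7 are relayed.

Step 2
Reactants: 3 (R)-4-(1,3-dioxolan-2-ylmethyl)oxan-2-one
Product: 5 (3R,4R)-4-(1,3-dioxolan-2-ylmethyl)-3-methyloxan-2-one, via lithium enolate 4 (not isolated)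
Conditions: LiN(iPr)2, THF, −78 °C; MeI, −78 to −40 °C
Reagents that add atoms: iodomethane, CI
Why: Lactone enolate alkylation with MeI places the methyl group trans to the C6 arm, although this centre is planarised again in step 4 and only the order of the two alkylations matters.

Step 3
Reactants: 6 4-methylpent-4-en-1-ol
Product: 7 5-iodo-2-methylpent-1-ene
Conditions: PPh3, I2, imidazole, CH2Cl2, 0 °C to rt
Reagents that add atoms: iodine, II
Why: Appel iodination converts the unhindered primary alcohol into the iodide through SN2 displacement of its alkoxyphosphonium salt and leaves the 1,1-disubstituted alkene untouched.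

Step 4
Reactants: 5 (3R,4R)-4-(1,3-dioxolan-2-ylmethyl)-3-methyloxan-2-one; 7 5-iodo-2-methylpent-1-ene
Product: 9 (3R,4R)-4-(1,3-dioxolan-2-ylmethyl)-3-methyl-3-(4-methylpent-4-en-1-yl)oxan-2-one, via lithium enolate 8 (not isolated)
Conditions: LiN(iPr)2, THF, −78 °C; 7, DMPU, −78 to 0 °C
Reagents that add atoms: none
Why: In this second lactone enolate alkylation the α-methyl enolate forces the C6 arm pseudo-axial (A(1,2) strain) and the primary iodide attacks the opposite face, so the chain enters trans to the arm and quaternary C5 is set as 3R by 1,2-induction from C6.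

Step 5
Reactants: 9 (3R,4R)-4-(1,3-dioxolan-2-ylmethyl)-3-methyl-3-(4-methylpent-4-en-1-yl)oxan-2-one
Product: 10 (2R,3R)-3-(1,3-dioxolan-2-ylmethyl)-2-methyl-2-(4-methylpent-4-en-1-yl)pentane-1,5-diol
Conditions: LiAlH4, THF, 0 °C to rt; H2O then aq. NaOH
Reagents that add atoms: none
Why: LiAlH4 reduction of the lactone gives the 1,5-diol without touching the acetal or the alkene and creates no stereocentre.

Step 6
Reactants: 10 (2R,3R)-3-(1,3-dioxolan-2-ylmethyl)-2-methyl-2-(4-methylpent-4-en-1-yl)pentane-1,5-diol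
Product: 11 (2R,3S)-3-(1,3-dioxolan-2-ylmethyl)-1,5-diiodo-2-methyl-2-(4-methylpent-4-en-1-yl)pentane
Conditions: PPh3, I2, imidazole, toluene, rt then 90 °C
Reagents that add atoms: iodine, II
Why: Garegg–Samuelsson (Appel-type) iodination converts both alcohols, the unhindered one at room temperature and the neopentyl one on heating, and is clean at this stage because no carbonyl oxygen is present that could close a ring onto the activated C4.

Step 7
Reactants: 11 (2R,3S)-3-(1,3-dioxolan-2-ylmethyl)-1,5-diiodo-2-methyl-2-(4-methylpent-4-en-1-yl)pentane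
Product: 12 (3R,4R)-3-(1,3-dioxolan-2-ylmethyl)-5-iodo-4-methyl-4-(4-methylpent-4-en-1-yl)pentanal
Conditions: Me3NO, DMSO, rt to 45 °C
Reagents that add atoms: trimethylamine N-oxide, C[N+](C)(C)[O-]
Why: Kornblum-type oxidation with an amine N-oxide depends on SN2 attack at the unhindered primary iodide followed by elimination to the aldehyde, so the neopentyl iodide at C4, which cannot be displaced, survives.

Step 8
Reactants: 12 (3R,4R)-3-(1,3-dioxolan-2-ylmethyl)-5-iodo-4-methyl-4-(4-methylpent-4-en-1-yl)pentanal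
Product: 13 (3S,4R)-3-(1,3-dioxolan-2-ylmethyl)-5-iodo-4-methyl-4-(4-methylpent-4-en-1-yl)pentanoic acid
Conditions: NaClO2, NaH2PO4, 2-methylbut-2-ene, t-BuOH/H2O, 0 °C to rt
Reagents that add atoms: sodium chlorite, [Na+].[O-]Cl=O
Why: Pinnick oxidation takes the aldehyde to the acid under buffered conditions, with 2-methylbut-2-ene scavenging hypochlorous acid so that the acetal, the alkene and the iodide are preserved.

Step 9
Reactants: 13 (3S,4R)-3-(1,3-dioxolan-2-ylmethyl)-5-iodo-4-methyl-4-(4-methylpent-4-en-1-yl)pentanoic acid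
Product: 14 (3S,4R)-3-(1,3-dioxolan-2-ylmethyl)-5-iodo-4-methyl-4-(4-methylpent-4-en-1-yl)-1-(morpholin-4-yl)pentan-1-one
Conditions: morpholine, EDC·HCl, HOBt (cat.), iPr2NEt, CH2Cl2, 0 °C to rt
Reagents that add atoms: morpholine, C1COCCN1
Why: Carbodiimide amide coupling gives the morpholine amide, chosen because it forms a stable Z enolate for step 10 and later reacts once with an alkynyl Grignard reagent in the manner of a Weinreb amide.

Step 10
Reactants: 14 (3S,4R)-3-(1,3-dioxolan-2-ylmethyl)-5-iodo-4-methyl-4-(4-methylpent-4-en-1-yl)-1-(morpholin-4-yl)pentan-1-one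
Product: 16 (2S,3S,4R)-3-(1,3-dioxolan-2-ylmethyl)-5-iodo-4-methyl-4-(4-methylpent-4-en-1-yl)-1-(morpholin-4-yl)-2-(prop-2-yn-1-yl)pentan-1-one, via lithium Z-enolate 15 (not isolated)
Conditions: LiN(iPr)2, THF, −78 °C; HC≡CCH2Br, −78 to −40 °C
Reagents that add atoms: 3-bromoprop-1-yne, C#CCBr
Why: Amide enolate alkylation under acyclic 1,2-induction: A(1,3) strain holds the C6–H bond in the plane of the Z enolate and 3-bromoprop-1-yne attacks anti to the very bulky quaternary C5 group, which sets C7 as 2S (trans to the C6 arm in the later ring), while the neopentyl iodide has no β-hydrogen and resists the base.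

Step 11
Reactants: 16 (2S,3S,4R)-3-(1,3-dioxolan-2-ylmethyl)-5-iodo-4-methyl-4-(4-methylpent-4-en-1-yl)-1-(morpholin-4-yl)-2-(prop-2-yn-1-yl)pentan-1-one
Product: 17 (2S,3S,4R)-3-(1,3-dioxolan-2-ylmethyl)-5-iodo-4-methyl-2-[(2-methyl-1,3-dioxolan-2-yl)methyl]-4-(4-methylpent-4-en-1-yl)-1-(morpholin-4-yl)pentan-1-one
Conditions: HOCH2CH2OH, Ph3PAuNTf2 (2 mol %), CH2Cl2, rt
Reagents that add atoms: ethane-1,2-diol, OCCO
Why: Gold-catalysed Markovnikov hydroalkoxylation of the terminal alkyne with ethane-1,2-diol delivers the methyl ketone directly as its dioxolane, so the acetonyl arm is never exposed as a free ketone before the Grignard step.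

Step 12
Reactants: 17 (2S,3S,4R)-3-(1,3-dioxolan-2-ylmethyl)-5-iodo-4-methyl-2-[(2-methyl-1,3-dioxolan-2-yl)methyl]-4-(4-methylpent-4-en-1-yl)-1-(morpholin-4-yl)pentan-1-one; 18 ethynylmagnesium bromide
Product: 19 (4S,5S,6R)-5-(1,3-dioxolan-2-ylmethyl)-7-iodo-6-methyl-4-[(2-methyl-1,3-dioxolan-2-yl)methyl]-6-(4-methylpent-4-en-1-yl)hept-1-yn-3-one
Conditions: HC≡CMgBr, THF, 0 °C to rt; inverse quench into cold aq. NH4Cl
Reagents that add atoms: none
Why: Acyl substitution of the morpholine amide by the alkynyl Grignard reagent stops at the ketone because the tetrahedral magnesium adduct persists until the cold acidic inverse quench, which also protonates the liberated morpholine before it can add to the ynone.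

Step 13
Reactants: 19 (4S,5S,6R)-5-(1,3-dioxolan-2-ylmethyl)-7-iodo-6-methyl-4-[(2-methyl-1,3-dioxolan-2-yl)methyl]-6-(4-methylpent-4-en-1-yl)hept-1-yn-3-one
Product: 20 (1Z,4S,5S,6R)-5-(1,3-dioxolan-2-ylmethyl)-1,7-diiodo-6-methyl-4-[(2-methyl-1,3-dioxolan-2-yl)methyl]-6-(4-methylpent-4-en-1-yl)hept-1-en-3-one
Conditions: LiI, AcOH, MeCN, 0 °C to rt
Reagents that add atoms: lithium iodide, [Li+].[I-]
Why: Conjugate hydroiodination of the ynone with LiI and AcOH is an anti addition under kinetic control at low temperature and so gives the (Z)-β-iodoenone.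

Step 14
Reactants: 20 (1Z,4S,5S,6R)-5-(1,3-dioxolan-2-ylmethyl)-1,7-diiodo-6-methyl-4-[(2-methyl-1,3-dioxolan-2-yl)methyl]-6-(4-methylpent-4-en-1-yl)hept-1-en-3-one
Product: 21 (5S,6S,7S)-6-(1,3-dioxolan-2-ylmethyl)-5-methyl-7-[(2-methyl-1,3-dioxolan-2-yl)methyl]-5-(4-methylpent-4-en-1-yl)cyclohept-2-en-1-one
Conditions: NiBr2·glyme (30 mol %), 4,4′-di-tert-butyl-2,2′-bipyridine (30 mol %), Mn powder, NaI, DMA, 30 °C, syringe-pump addition of 20 (final 0.005 M)
Reagents that add atoms: none
Why: Zerovalent nickel inserts into the activated alkenyl C–I bond with retention to give a carbonyl-chelated (Z)-β-acylalkenyl nickel iodide, while a monovalent nickel species abstracts iodine from C4; the neopentyl radical is captured at nickel and the C(sp3)–C(sp2) bond forms by reductive elimination (direct radical attack at C3 with loss of iodine would give the same product), Mn returning nickel to its low-valent state. The closest known reaction type is the nickel-catalysed reductive cross-electrophile coupling of alkyl iodides with alkenyl halides, here made intramolecular by slow addition. The seven-membered ring closes at C3 in a 7-endo sense and the Z geometry of the iodoenone becomes the cis C2=C3 bond. No stereocentre is formed and C5, C6 and C7 are carried through unchanged. The step needs cross-selectivity between the two C–I bonds, secured by their different modes of activation, and freedom from β-hydride loss, secured because C4 sits between C3 and the quaternary C5. High dilution disfavours dimerisation, the gem-disubstituted C5 favours the folded chain, and the precursor offers the C4 radical no alkene within 5-exo reach.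

Step 15
Reactants: 21 (5S,6S,7S)-6-(1,3-dioxolan-2-ylmethyl)-5-methyl-7-[(2-methyl-1,3-dioxolan-2-yl)methyl]-5-(4-methylpent-4-en-1-yl)cyclohept-2-en-1-one
Product: 22 (5S,6S,7S)-6-(1,3-dioxolan-2-ylmethyl)-5-methyl-7-[(2-methyl-1,3-dioxolan-2-yl)methyl]-5-(4-methylpent-3-en-1-yl)cyclohept-2-en-1-one
Conditions: chloro[N,N′-bis(3,5-di-tert-butylsalicylidene)cyclohexane-1,2-diaminato]cobalt, Co(salen)Cl (3 mol %), PhSiH3 (6 mol %), benzene, rt
Reagents that add atoms: none
Why: Cobalt-hydride hydrogen-atom-transfer alkene isomerisation moves the 1,1-disubstituted double bond one position along the chain into the thermodynamically preferred trisubstituted position, the catalytic amount of silane leaving the enone unreduced.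

Step 16
Reactants: 22 (5S,6S,7S)-6-(1,3-dioxolan-2-ylmethyl)-5-methyl-7-[(2-methyl-1,3-dioxolan-2-yl)methyl]-5-(4-methylpent-3-en-1-yl)cyclohept-2-en-1-one
Product: 23 (5S,6S,7S)-6-(1,3-dioxolan-2-ylmethyl)-2-(hydroxymethyl)-5-methyl-7-[(2-methyl-1,3-dioxolan-2-yl)methyl]-5-(4-methylpent-3-en-1-yl)cyclohept-2-en-1-one
Conditions: aq. HCHO (37 %), DMAP, THF/H2O, rt
Reagents that add atoms: formaldehyde, C=O
Why: Morita–Baylis–Hillman reaction: DMAP adds reversibly to C3, the enolate captures formaldehyde at C2 and elimination restores the enone, under conditions mild enough for the acetals and for C7.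

Step 17
Reactants: 23 (5S,6S,7S)-6-(1,3-dioxolan-2-ylmethyl)-2-(hydroxymethyl)-5-methyl-7-[(2-methyl-1,3-dioxolan-2-yl)methyl]-5-(4-methylpent-3-en-1-yl)cyclohept-2-en-1-one
Product: 24 (5S,6S,7S)-2-(hydroxymethyl)-5-methyl-5-(4-methylpent-3-en-1-yl)-6-(2-oxoethyl)-7-(2-oxopropyl)cyclohept-2-en-1-one
Conditions: 1 M HCl, THF, rt to 40 °C
Reagents that add atoms: water, O
Why: Acid-catalysed acetal hydrolysis releases the aldehyde and the methyl ketone in one operation at a stage where neither a silyl ether nor the enol ester is present.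

Step 18
Reactants: 24 (5S,6S,7S)-2-(hydroxymethyl)-5-methyl-5-(4-methylpent-3-en-1-yl)-6-(2-oxoethyl)-7-(2-oxopropyl)cyclohept-2-en-1-one; 25 3-methylbut-2-enoic anhydride
Product: 27 (E)-2-[(1S,2S,7S)-7-methyl-7-(4-methylpent-3-en-1-yl)-3-oxo-2-(2-oxopropyl)-4-{[(triethylsilyl)oxy]methyl}cyclohept-4-en-1-yl]ethenyl 3-methylbut-2-enoate, via triethylsilyl ether 26 (not isolated)
Conditions: Et3SiCl, Et3N, DMAP (cat.), CH2Cl2, 0 °C; then 25, Et3N, rt
Reagents that add atoms: chlorotriethylsilane, CC[Si](Cl)(CC)CC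
Why: Silylation of the primary alcohol followed in the same flask by DMAP-catalysed O-acylation of the aldehyde enolate (the ketones are not enolised by Et3N) should give the enol ester mainly as the more stable E isomer, the Z isomer being removed by chromatography.

Step 19
Reactants: 27 (E)-2-[(1S,2S,7S)-7-methyl-7-(4-methylpent-3-en-1-yl)-3-oxo-2-(2-oxopropyl)-4-{[(triethylsilyl)oxy]methyl}cyclohept-4-en-1-yl]ethenyl 3-methylbut-2-enoate
Product: 28 (E)-2-[(1S,2S,7S)-4-(hydroxymethyl)-7-methyl-7-(4-methylpent-3-en-1-yl)-3-oxo-2-(2-oxopropyl)cyclohept-4-en-1-yl]ethenyl 3-methylbut-2-enoate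
Conditions: HF·pyridine, pyridine, THF, 0 °C
Reagents that add atoms: none
Why: Fluoride-induced desilylation with buffered HF·pyridine frees the primary alcohol without cleaving the enol ester.

Step 20
Reactants: 28 (E)-2-[(1S,2S,7S)-4-(hydroxymethyl)-7-methyl-7-(4-methylpent-3-en-1-yl)-3-oxo-2-(2-oxopropyl)cyclohept-4-en-1-yl]ethenyl 3-methylbut-2-enoate
Product: 29 (E)-2-[(1S,2S,7S)-7-[(3S)-3-hydroperoxy-4-methylpent-4-en-1-yl]-4-(hydroxymethyl)-7-methyl-3-oxo-2-(2-oxopropyl)cyclohept-4-en-1-yl]ethenyl 3-methylbut-2-enoate (CNP0216745.1)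
Conditions: O2, tetraphenylporphyrin (cat.), visible light, CH2Cl2, −20 °C; HPLC separation
Reagents that add atoms: oxygen, O=O
Why: Schenck ene reaction: singlet oxygen attacks only the electron-rich trisubstituted alkene and, on abstraction of a methyl hydrogen, places the hydroperoxide on the secondary carbon without facial control, so the (S)-epimer is separated by HPLC from its C-epimer and from the tertiary regioisomer.

Compound list

1 | 5,6-dihydro-2H-pyran-2-one | O=C1C=CCCO1 | starting material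
2 | (1,3-dioxolan-2-ylmethyl)magnesium bromide | Br[Mg]CC1OCCO1 | starting material
3 | (R)-4-(1,3-dioxolan-2-ylmethyl)oxan-2-one | O=C1C[C@@H](CC2OCCO2)CCO1 | intermediate
4 | lithium enolate of 3, lithium (4R)-4-(1,3-dioxolan-2-ylmethyl)-5,6-dihydro-4H-pyran-2-olate | [Li]OC1=C[C@@H](CC2OCCO2)CCO1 | intermediate
5 | (3R,4R)-4-(1,3-dioxolan-2-ylmethyl)-3-methyloxan-2-one | C[C@H]([C@@H](CC1OCCO1)CCO2)C2=O | intermediate
6 | 4-methylpent-4-en-1-ol | C=C(C)CCCO | starting material
7 | 5-iodo-2-methylpent-1-ene | C=C(C)CCCI | intermediate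
8 | lithium enolate of 5, lithium (4R)-4-(1,3-dioxolan-2-ylmethyl)-3-methyl-5,6-dihydro-4H-pyran-2-olate | [Li]OC1=C(C)[C@@H](CC2OCCO2)CCO1 | intermediate
9 | (3R,4R)-4-(1,3-dioxolan-2-ylmethyl)-3-methyl-3-(4-methylpent-4-en-1-yl)oxan-2-one | C=C(C)CCC[C@@]([C@@H](CC1OCCO1)CCO2)(C)C2=O | intermediate
10 | (2R,3R)-3-(1,3-dioxolan-2-ylmethyl)-2-methyl-2-(4-methylpent-4-en-1-yl)pentane-1,5-diol | C=C(C)CCC[C@@]([C@@H](CC1OCCO1)CCO)(C)CO | intermediate
11 | (2R,3S)-3-(1,3-dioxolan-2-ylmethyl)-1,5-diiodo-2-methyl-2-(4-methylpent-4-en-1-yl)pentane | C=C(C)CCC[C@@]([C@@H](CC1OCCO1)CCI)(C)CI | intermediate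
12 | (3R,4R)-3-(1,3-dioxolan-2-ylmethyl)-5-iodo-4-methyl-4-(4-methylpent-4-en-1-yl)pentanal | C=C(C)CCC[C@@]([C@@H](CC1OCCO1)CC=O)(C)CI | intermediate
13 | (3S,4R)-3-(1,3-dioxolan-2-ylmethyl)-5-iodo-4-methyl-4-(4-methylpent-4-en-1-yl)pentanoic acid | C=C(C)CCC[C@@]([C@@H](CC1OCCO1)CC(=O)O)(C)CI | intermediate
14 | (3S,4R)-3-(1,3-dioxolan-2-ylmethyl)-5-iodo-4-methyl-4-(4-methylpent-4-en-1-yl)-1-(morpholin-4-yl)pentan-1-one | C=C(C)CCC[C@@]([C@@H](CC1OCCO1)CC(=O)N2CCOCC2)(C)CI | intermediate
15 | lithium Z-enolate of 14, lithium (1Z,3S,4R)-3-(1,3-dioxolan-2-ylmethyl)-5-iodo-4-methyl-4-(4-methylpent-4-en-1-yl)-1-(morpholin-4-yl)pent-1-en-1-olate | C=C(C)CCC[C@@]([C@@H](CC1OCCO1)/C=C(\O[Li])N2CCOCC2)(C)CI | intermediate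
16 | (2S,3S,4R)-3-(1,3-dioxolan-2-ylmethyl)-5-iodo-4-methyl-4-(4-methylpent-4-en-1-yl)-1-(morpholin-4-yl)-2-(prop-2-yn-1-yl)pentan-1-one | C=C(C)CCC[C@@]([C@@H](CC1OCCO1)[C@H](CC#C)C(=O)N2CCOCC2)(C)CI | intermediate
17 | (2S,3S,4R)-3-(1,3-dioxolan-2-ylmethyl)-5-iodo-4-methyl-2-[(2-methyl-1,3-dioxolan-2-yl)methyl]-4-(4-methylpent-4-en-1-yl)-1-(morpholin-4-yl)pentan-1-one | C=C(C)CCC[C@@]([C@@H](CC1OCCO1)[C@H](CC2(C)OCCO2)C(=O)N3CCOCC3)(C)CI | intermediate
18 | ethynylmagnesium bromide | C#C[Mg]Br | starting material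
19 | (4S,5S,6R)-5-(1,3-dioxolan-2-ylmethyl)-7-iodo-6-methyl-4-[(2-methyl-1,3-dioxolan-2-yl)methyl]-6-(4-methylpent-4-en-1-yl)hept-1-yn-3-one | C=C(C)CCC[C@@]([C@@H](CC1OCCO1)[C@H](CC2(C)OCCO2)C(=O)C#C)(C)CI | intermediate
20 | (1Z,4S,5S,6R)-5-(1,3-dioxolan-2-ylmethyl)-1,7-diiodo-6-methyl-4-[(2-methyl-1,3-dioxolan-2-yl)methyl]-6-(4-methylpent-4-en-1-yl)hept-1-en-3-one | C=C(C)CCC[C@@]([C@@H](CC1OCCO1)[C@H](CC2(C)OCCO2)C(=O)/C=C\I)(C)CI | intermediate
21 | (5S,6S,7S)-6-(1,3-dioxolan-2-ylmethyl)-5-methyl-7-[(2-methyl-1,3-dioxolan-2-yl)methyl]-5-(4-methylpent-4-en-1-yl)cyclohept-2-en-1-one | C=C(C)CCC[C@@]1(C)CC=CC(=O)[C@@H](CC2(C)OCCO2)[C@@H]1CC3OCCO3 | intermediate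
22 | (5S,6S,7S)-6-(1,3-dioxolan-2-ylmethyl)-5-methyl-7-[(2-methyl-1,3-dioxolan-2-yl)methyl]-5-(4-methylpent-3-en-1-yl)cyclohept-2-en-1-one | CC(C)=CCC[C@@]1(C)CC=CC(=O)[C@@H](CC2(C)OCCO2)[C@@H]1CC3OCCO3 | intermediate
23 | (5S,6S,7S)-6-(1,3-dioxolan-2-ylmethyl)-2-(hydroxymethyl)-5-methyl-7-[(2-methyl-1,3-dioxolan-2-yl)methyl]-5-(4-methylpent-3-en-1-yl)cyclohept-2-en-1-one | CC(C)=CCC[C@@]1(C)CC=C(CO)C(=O)[C@@H](CC2(C)OCCO2)[C@@H]1CC3OCCO3 | intermediate
24 | (5S,6S,7S)-2-(hydroxymethyl)-5-methyl-5-(4-methylpent-3-en-1-yl)-6-(2-oxoethyl)-7-(2-oxopropyl)cyclohept-2-en-1-one | CC(C)=CCC[C@@]1(C)CC=C(CO)C(=O)[C@@H](CC(C)=O)[C@@H]1CC=O | intermediate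
25 | 3-methylbut-2-enoic anhydride | CC(C)=CC(=O)OC(=O)C=C(C)C | starting material
26 | triethylsilyl ether of 24, (5S,6S,7S)-5-methyl-5-(4-methylpent-3-en-1-yl)-6-(2-oxoethyl)-7-(2-oxopropyl)-2-{[(triethylsilyl)oxy]methyl}cyclohept-2-en-1-one | CC(C)=CCC[C@@]1(C)CC=C(CO[Si](CC)(CC)CC)C(=O)[C@@H](CC(C)=O)[C@@H]1CC=O | intermediate
27 | (E)-2-[(1S,2S,7S)-7-methyl-7-(4-methylpent-3-en-1-yl)-3-oxo-2-(2-oxopropyl)-4-{[(triethylsilyl)oxy]methyl}cyclohept-4-en-1-yl]ethenyl 3-methylbut-2-enoate | CC(C)=CCC[C@@]1(C)CC=C(CO[Si](CC)(CC)CC)C(=O)[C@@H](CC(C)=O)[C@@H]1/C=C/OC(=O)C=C(C)C | intermediate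
28 | (E)-2-[(1S,2S,7S)-4-(hydroxymethyl)-7-methyl-7-(4-methylpent-3-en-1-yl)-3-oxo-2-(2-oxopropyl)cyclohept-4-en-1-yl]ethenyl 3-methylbut-2-enoate | CC(C)=CCC[C@@]1(C)CC=C(CO)C(=O)[C@@H](CC(C)=O)[C@@H]1/C=C/OC(=O)C=C(C)C | intermediate
29 | (E)-2-[(1S,2S,7S)-7-[(3S)-3-hydroperoxy-4-methylpent-4-en-1-yl]-4-(hydroxymethyl)-7-methyl-3-oxo-2-(2-oxopropyl)cyclohept-4-en-1-yl]ethenyl 3-methylbut-2-enoate (CNP0216745.1) | C=C(C)[C@H](CC[C@@]1(C)CC=C(CO)C(=O)[C@@H](CC(C)=O)[C@@H]1/C=C/OC(=O)C=C(C)C)OO | target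

Total step count: 20. Longest linear sequence: 19 steps (steps 1, 2 and 4 to 20, from 1 to 29); step 3 is a one-step side branch.

Steps most likely to fail

Step 14 (ring closure). The C4 radical may be lost before nickel captures it: 1,5-hydrogen shift from the acetal or allylic positions, attack on the remote alkene or intermolecular coupling can compete, and iodide may scramble the Z geometry of the iodoenone before insertion. The fallback sets out from ynone 19, one step earlier, and replaces the organonickel closure by a free-radical chain cyclisation: (Me3Si)3SiH and Et3B/air in toluene under slow addition. The silyl radical abstracts iodine from C4, the neopentyl radical adds in a 7-endo mode to the terminal ynone carbon C3, and the α-keto vinyl radical is reduced by the silane to the ring enone, which can only be cis. This returns to the route at 21 and makes no new compound (F0).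

Step 1 (conjugate addition). Face discrimination may be insufficient, because the tetrahydrofuran that comes with the Grignard solution erodes the selectivity of copper–diphosphine catalysts, and 1,2-addition may compete. The fallback sets out from 1 and uses a rhodium-catalysed Hayashi–Miyaura 1,4-addition of KF3BCH=CH2 ([Rh(cod)Cl]2, the BINAP antipode that gives the S product, dioxane/H2O) to reach (S)-4-ethenyloxan-2-one F1. Hydroboration with disiamylborane and direct oxidation of the organoborane with [C5H5NH][CrO3Cl] then gives (R)-2-(2-oxooxan-4-yl)acetaldehyde F2. The free 2-hydroxyethyl lactone is deliberately avoided, since it could racemise by degenerate translactonisation. Acetalisation with ethane-1,2-diol and TsOH returns to the route at 3.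

Step 10 (C7 alkylation). Facial discrimination in the acyclic enolate may be poor, and proton transfer from the propargylic halide or slow O-alkylation onto C4 may intervene. The fallback sets out from acid 13 and puts the new centre under auxiliary control (Evans alkylation, matched with the substrate bias). Acylation of (S)-4-benzyloxazolidin-2-one through the pivaloyl mixed anhydride gives the N-acyl oxazolidinone F3. NaN(SiMe3)2 and 3-bromoprop-1-yne at −78 °C give the propargylated imide F4. Gold-catalysed ketalisation as in step 11 gives the ketal imide F5, and Me2AlN(OMe)Me converts it into the Weinreb amide F6. HC≡CMgBr then returns to the route at 19.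

Further compounds

F0 | step 14 | none | none
F1 | step 1 | (S)-4-ethenyloxan-2-one | O=C1C[C@@H](C=C)CCO1
F2 | step 1 | (R)-2-(2-oxooxan-4-yl)acetaldehyde | O=C1C[C@@H](CC=O)CCO1
F3 | step 10 | (4S)-4-benzyl-3-[(3S,4R)-3-(1,3-dioxolan-2-ylmethyl)-5-iodo-4-methyl-4-(4-methylpent-4-en-1-yl)pentanoyl]-1,3-oxazolidin-2-one | C=C(C)CCC[C@@]([C@@H](CC1OCCO1)CC(=O)N2C(=O)OC[C@@H]2Cc3ccccc3)(C)CI
F4 | step 10 | (4S)-4-benzyl-3-[(2S,3S,4R)-3-(1,3-dioxolan-2-ylmethyl)-5-iodo-4-methyl-4-(4-methylpent-4-en-1-yl)-2-(prop-2-yn-1-yl)pentanoyl]-1,3-oxazolidin-2-one | C=C(C)CCC[C@@]([C@@H](CC1OCCO1)[C@H](CC#C)C(=O)N2C(=O)OC[C@@H]2Cc3ccccc3)(C)CI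
F5 | step 10 | (4S)-4-benzyl-3-[(2S,3S,4R)-3-(1,3-dioxolan-2-ylmethyl)-5-iodo-4-methyl-2-[(2-methyl-1,3-dioxolan-2-yl)methyl]-4-(4-methylpent-4-en-1-yl)pentanoyl]-1,3-oxazolidin-2-one | C=C(C)CCC[C@@]([C@@H](CC1OCCO1)[C@H](CC2(C)OCCO2)C(=O)N3C(=O)OC[C@@H]3Cc4ccccc4)(C)CI
F6 | step 10 | (2S,3S,4R)-3-(1,3-dioxolan-2-ylmethyl)-5-iodo-N-methoxy-N,4-dimethyl-2-[(2-methyl-1,3-dioxolan-2-yl)methyl]-4-(4-methylpent-4-en-1-yl)pentanamide | C=C(C)CCC[C@@]([C@@H](CC1OCCO1)[C@H](CC2(C)OCCO2)C(=O)N(C)OC)(C)CI
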